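In the zeta run, at 25 °C, first product goes from 7% at 6.00 min to 24% at 15.0 min, and I read the rate from that rise.

| flask | substrate | solid reagent | temperature | remark | time |
|---|---|---|---|---|---|
| theta | 0.050 M | 0.15 M | −10 °C | run made earlier |  |
| zeta | 0.20 M | 0.15 M | 25 °C | run made earlier |  |
| grey | 0.10 M | 0.150 M |  | at −5 °C until 10 min, from then on at 55 °C | 30 min |
| amber | 0.10 M | 0.150 M | 25 °C |  | 30 min |
| green | 0.10 M | 0.150 M | −5 °C |  | 30 min |
| teal | 0.10 M | 0.150 M | 55 °C |  | 30 min |

| run | time / min | first product / % |
|---|---|---|
| theta | 15.0 | 3 |
| theta | 30.0 | 6 |
| theta | 80.0 | 15 |
| theta | 240 | 32 |
| zeta | 3.00 | 3 |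
| zeta | 6.00 | 7 |
| zeta | 15.0 | 24 |
| zeta | 40.0 | 35 |

(standard deviation of a reading: 2 percentage points)

- solid, in amounts per volume of the solution: solid reagent
- the analysis behind the earlier runs scatters by 2 percentage points, standard deviation
- steps under discussion: substrate + partner -> first product; partner + first product -> bis adduct; solid reagent <-> partner
- at the start none of the solid reagent is in solution

1. the flask that comes out highest in amount of first product, in percent of the substrate charged, or "all alike" when all lie within 1.5 percentage points (grey / amber / green / teal / all alike)
2. first product at the end, in percent of the substrate charged, grey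
3. first product at the end, in percent of the substrate charged, amber
4. first product at the end, in percent of the substrate charged, green
5. first product at the end, in percent of the substrate charged, teal

I reckon with the fraction of substrate left. My quantity is the exposure, the natural logarithm of one over that fraction. While c(partner) stays constant (pseudo-first-order), exposure is a rate per minute times time. I assume both steps run equally fast, so first product equals exposure times fraction left, with a peak of 36.8% at exposure one. A relative error in the rate then reaches first product multiplied by one minus the exposure. Near the peak the rate matters little, and at low exposure it passes through whole. While c(partner) stays constant, the substrate charge doesn't enter exposure, and the solid reagent charge enters as the limit on what can be used. Reagent used per substrate charged is the substrate lost plus the bis adduct, which takes a second partner.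

So the rate needs knowing. Zeta gives 0.0224 min⁻¹, taking what is made for what is gone, and the scatter puts 16.6% on it. For amber the exposure 0.673 gives 34.3%, give or take 1.9 percentage points. Amber uses 63.6% of the substrate charged in reagent, less than the 150% charged. Theta gives 0.002031 min⁻¹. Interpolating in degrees, green has exposure 0.0859, hence 7.88%. Extrapolated roughly, teal reaches 5.27 and grey's hot part 3.51. But exposure 2 already uses 146% of the substrate charged, so I stop both there, at 27.1%. I expect amber highest.

The forecast says amber, with grey 31%, amber 34%, green 7%, teal 24%: “Amber is likely highest, narrowly”.

The flasks give amber highest: grey 26.8%, amber 34.9%, green 7.64%, teal 24.5%. Amber at 30.0 min still holds 53.5% of its substrate and 39.6% of its solid reagent, against 51.0% left by my exposure of 0.673.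

    substrate + partner → first product (k = 0.0110 M⁻¹ s⁻¹, Ea = 46.0 kJ mol⁻¹)
    partner + first product → bis adduct (k = 0.00950 M⁻¹ s⁻¹, Ea = 53.0 kJ mol⁻¹)
    solid reagent ⇌ partner, rate k3*(cs3 - [partner]) while solid is left; crystals form when [partner] > cs3 (solubility = 34.0 mM, k = 0.0210 s⁻¹)
    (constants at 25 °C)

A neighbour flask, like grey but with 0.037 M of solid reagent, has a charge of 0.370 per substrate. Taken as exposure, that uses 36.3% and gives 69.1% left and 25.6% first product. The neighbour flask gives 69.0% of its substrate left and 25.1% first product, with solid reagent at 0%.

The runs were computed with constants of no real substance; scatter was added.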